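**Plan**
- Retrosynthesis: the C5 benzyl ether and the lactone C2–O1 bond are cut first, then bond C8–C8a of ring A. This unfolds ring A into a C3-branched 4-benzyloxy-6-(2-oxoalkyl)-2-pyranone. The ketone chain is then cut at the pyranone 6-CH2 (aldol), and the branch at the pyranone C3–CH(Ph) bond (conjugate addition to cinnamaldehyde).
- Enabling feature: ring A (chroman-2-one numbering) carries oxygen on C5, C7 and C8a, the acyl group on C8 and hydrogen on C6. This is the Claisen folding pattern of a tetraketide whose C4a bears the C4 stereocentre, so a pyranone can serve as the masked chain.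
- Forward order: the pyranone ring is bought as triacetic acid lactone. The stereogenic branch is attached at C3, the aryl-butanone chain at the 6-methyl group, ring A is closed by Claisen recyclization, the lactone ring is closed next, and the benzyl group is removed last.
- Stereochemistry: the single (4S) centre is set in step 1 by the (S)-diphenylprolinol silyl ether catalyst and is never enolisable afterwards.

Key step: step 7

Remark: lactol 4 and carbinol 10 are epimer mixtures at the oxygen-bearing carbon; this has no consequence because that carbon is oxidised in the following step.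

**Step 1**
Reactants: 1 triacetic acid lactone (4-hydroxy-6-methyl-2H-pyran-2-one); 2 (E)-cinnamaldehyde
Product: 4 (4S)-2-hydroxy-7-methyl-4-phenyl-3,4-dihydro-2H,5H-pyrano[4,3-b]pyran-5-one (both C2 epimers), via open-chain Michael aldehyde 3 (not isolated)
Conditions: (S)-α,α-diphenylprolinol trimethylsilyl ether (20 mol %), CH2Cl2, 0 °C to rt
Reagents that add atoms: none
Why: Iminium-catalysed Michael addition of an acidic 4-hydroxy-2-pyranone through C3 to an enal, followed by hemiacetal closure onto the 4-OH, is known for this nucleophile class; the CPh2(OSiMe3) group of the (S)-catalyst blocks one face of the s-trans (E)-iminium ion, so C3 adds to the open face of the β-carbon and sets the (S)-centre.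

**Step 2**
Reactants: 4 lactol
Product: 5 (4S)-7-methyl-4-phenyl-3,4-dihydro-2H,5H-pyrano[4,3-b]pyran-2,5-dione
Conditions: Dess–Martin periodinane (1.3 equiv), CH2Cl2, rt
Reagents that add atoms: none
Why: Dess–Martin oxidation of a lactol to the lactone proceeds under neutral conditions that touch neither the pyranone nor the benzylic stereocentre.

**Step 3**
Reactants: 5 enol lactone
Product: 6 methyl (3S)-3-(4-hydroxy-6-methyl-2-oxo-2H-pyran-3-yl)-3-phenylpropanoate
Conditions: K2CO3 (1.2 equiv), MeOH, 0 °C to rt; then 1 M HCl
Reagents that add atoms: methanol, CO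
Why: Base-mediated methanolysis (transesterification) of the enol lactone is fast because the acyl group sits on the acidic pyranone 4-oxygen, and the 4-olate formed protects the pyranone from further attack and cannot undergo retro-Michael loss of the branch.

**Step 4**
Reactants: 6 hydroxypyranone ester
Product: 7 methyl (3S)-3-[4-(benzyloxy)-6-methyl-2-oxo-2H-pyran-3-yl]-3-phenylpropanoate
Conditions: BnBr (1.2 equiv), K2CO3 (1.5 equiv), DMF, rt
Reagents that add atoms: benzyl bromide, BrCc1ccccc1
Why: Williamson O-alkylation of a 4-hydroxy-2-pyranone olate with a benzylic bromide normally favours the 4-alkoxy-2-pyranone over the 2-alkoxy-4-pyranone, and C-alkylation is not expected because C3 is already substituted.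

**Step 5**
Reactants: 7 benzyloxypyranone; 8 3-(4-methoxyphenyl)propanal
Product: 10 methyl (3S)-3-{4-(benzyloxy)-6-[2-hydroxy-4-(4-methoxyphenyl)butyl]-2-oxo-2H-pyran-3-yl}-3-phenylpropanoate (both carbinol epimers), via lithium dienolate 9 (not isolated)
Conditions: LiN(SiMe3)2 (1.05 equiv), THF, −78 °C; then 8 (1.2 equiv), −78 °C; aq. NH4Cl
Reagents that add atoms: none
Why: Lateral (vinylogous) deprotonation of the 6-methyl group of a 4-alkoxy-2-pyranone followed by aldol addition is standard; these protons are several pKa units more acidic than those of the methyl ester, so one equivalent of amide base at −78 °C should metalate only there, and the aldolate consumes no further base.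

**Step 6**
Reactants: 10 carbinol
Product: 11 methyl (3S)-3-{4-(benzyloxy)-6-[4-(4-methoxyphenyl)-2-oxobutyl]-2-oxo-2H-pyran-3-yl}-3-phenylpropanoate
Conditions: Dess–Martin periodinane (1.3 equiv), CH2Cl2, 0 °C to rt
Reagents that add atoms: none
Why: Dess–Martin oxidation of the secondary alcohol converges both epimers on the 6-(2-oxoalkyl)pyranone under non-basic conditions that leave the ester, the benzyl ether and the stereocentre alone.

**Step 7**
Reactants: 11 6-(2-oxoalkyl)pyranone
Product: 13 methyl (3S)-3-{6-(benzyloxy)-2,4-dihydroxy-3-[3-(4-methoxyphenyl)propanoyl]phenyl}-3-phenylpropanoate, via acyclic diketo diester 12 (not isolated)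
Conditions: Mg(OMe)2 (4 equiv), MeOH, reflux; then 1 M HCl, 0 °C
Reagents that add atoms: none
Why: Methoxide from Mg(OMe)2 adds to the lactone carbonyl of the pyranone and the ring oxygen leaves as the enolate of the neighbouring ketone, giving the magnesium-chelated acyclic diketo diester 12; its carbanion between the two ketones (future C8) then attacks the unsaturated ester carbonyl (future C8a), methoxide is expelled and the cyclohexenetrione enolises to aromatic ring A. The closest known reaction type is the Mg(OMe)2-induced Claisen recyclization of 4-alkoxy-6-(2-oxoalkyl)-2-pyranones to acylphloroglucinol monoethers, applied here to a C3-branched pyranone. Ring A closes in a 6-exo-trig Dieckmann-type (Claisen) mode on the opened chain, because the geometry of the intact pyranone does not allow the side-chain carbanion to reach the carbonyl across the ring. No stereocentre is formed, and the existing one (benzylic, β to the ester, not enolisable by methoxide) is carried through. The step needs Claisen rather than aldol folding and no retro-Claisen cleavage: the carbon an aldol closure would use is fully substituted and locked in the benzyl enol ether, and chelation of the diketonate by the magnesium ion holds the nucleophile next to the ester and shields the diketone from methoxide. The former lactone carbonyl oxygen ends as the only free hydroxyl beside the branched carbon, which fixes the regiochemistry of the later lactonization.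

**Step 8**
Reactants: 13 acylphloroglucinol ester
Product: 14 (4S)-5-(benzyloxy)-7-hydroxy-8-[3-(4-methoxyphenyl)propanoyl]-4-phenyl-3,4-dihydro-2H-chromen-2-one
Conditions: TsOH·H2O (10 mol %), toluene, 4 Å MS, 80 °C
Reagents that add atoms: none
Why: Acid-catalysed lactonization (intramolecular transesterification) closes the six-membered aryl lactone, and since the other oxygen ortho to the branch is benzylated, only the hydroxyl between the acyl group and the branch can react, so only the 8-acyl lactone can form.

**Step 9**
Reactants: 14 benzyl ether lactone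
Product: 15 (4S)-5,7-dihydroxy-8-[3-(4-methoxyphenyl)propanoyl]-4-phenyl-3,4-dihydro-2H-chromen-2-one (CNP0240692.1)
Conditions: H2 (1 atm), Pd/C (10 wt %), EtOAc, rt
Reagents that add atoms: none
Why: Catalytic hydrogenolysis of an aryl benzyl ether over Pd/C is selective at one atmosphere and room temperature, where the hydrogen-bonded aryl ketone, the lactone and the C4 centre should be inert.

**Compound list**
1 | triacetic acid lactone (4-hydroxy-6-methyl-2H-pyran-2-one) | CC1=CC(O)=CC(=O)O1 | starting material
2 | (E)-cinnamaldehyde | O=C/C=C/c1ccccc1 | starting material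
3 | (3S)-3-(4-hydroxy-6-methyl-2-oxo-2H-pyran-3-yl)-3-phenylpropanal | O=CC[C@H](C1=C(O)C=C(C)OC1=O)c1ccccc1 | intermediate
4 | (4S)-2-hydroxy-7-methyl-4-phenyl-3,4-dihydro-2H,5H-pyrano[4,3-b]pyran-5-one (C2 epimers) | OC1C[C@@H](c2ccccc2)C2=C(O1)C=C(C)OC2=O | intermediate
5 | (4S)-7-methyl-4-phenyl-3,4-dihydro-2H,5H-pyrano[4,3-b]pyran-2,5-dione | O=C1C[C@@H](c2ccccc2)C2=C(O1)C=C(C)OC2=O | intermediate
6 | methyl (3S)-3-(4-hydroxy-6-methyl-2-oxo-2H-pyran-3-yl)-3-phenylpropanoate | COC(=O)C[C@H](C1=C(O)C=C(C)OC1=O)c1ccccc1 | intermediate
7 | methyl (3S)-3-[4-(benzyloxy)-6-methyl-2-oxo-2H-pyran-3-yl]-3-phenylpropanoate | COC(=O)C[C@H](C1=C(OCc2ccccc2)C=C(C)OC1=O)c1ccccc1 | intermediate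
8 | 3-(4-methoxyphenyl)propanal | O=CCCc1ccc(OC)cc1 | starting material
9 | lithium dienolate of 7 (6-methylene carbanion) | COC(=O)C[C@H](C1=C(OCc2ccccc2)C=C([CH2-])OC1=O)c1ccccc1.[Li+] | intermediate
10 | methyl (3S)-3-{4-(benzyloxy)-6-[2-hydroxy-4-(4-methoxyphenyl)butyl]-2-oxo-2H-pyran-3-yl}-3-phenylpropanoate (carbinol epimers) | COC(=O)C[C@H](C1=C(OCc2ccccc2)C=C(CC(O)CCc2ccc(OC)cc2)OC1=O)c1ccccc1 | intermediate
11 | methyl (3S)-3-{4-(benzyloxy)-6-[4-(4-methoxyphenyl)-2-oxobutyl]-2-oxo-2H-pyran-3-yl}-3-phenylpropanoate | COC(=O)C[C@H](C1=C(OCc2ccccc2)C=C(CC(=O)CCc2ccc(OC)cc2)OC1=O)c1ccccc1 | intermediate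
12 | dimethyl (2E,3S)-2-[1-(benzyloxy)-7-(4-methoxyphenyl)-3,5-dioxoheptylidene]-3-phenylpentanedioate | COC(=O)/C(=C(/OCc1ccccc1)CC(=O)CC(=O)CCc1ccc(OC)cc1)[C@@H](CC(=O)OC)c1ccccc1 | intermediate
13 | methyl (3S)-3-{6-(benzyloxy)-2,4-dihydroxy-3-[3-(4-methoxyphenyl)propanoyl]phenyl}-3-phenylpropanoate | COC(=O)C[C@H](c1c(OCc2ccccc2)cc(O)c(C(=O)CCc2ccc(OC)cc2)c1O)c1ccccc1 | intermediate
14 | (4S)-5-(benzyloxy)-7-hydroxy-8-[3-(4-methoxyphenyl)propanoyl]-4-phenyl-3,4-dihydro-2H-chromen-2-one | COc1ccc(CCC(=O)c2c(O)cc(OCc3ccccc3)c3c2OC(=O)C[C@H]3c2ccccc2)cc1 | intermediate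
15 | (4S)-5,7-dihydroxy-8-[3-(4-methoxyphenyl)propanoyl]-4-phenyl-3,4-dihydro-2H-chromen-2-one | COc1ccc(CCC(=O)c2c(O)cc(O)c3c2OC(=O)C[C@H]3c2ccccc2)cc1 | target

**Count**
Total step count: 9. Longest linear sequence: 9 steps (1 to 15).

**Steps most likely to fail**

1. Step 7. Methoxide may exchange the benzyl enol ether for a methyl ether by addition–elimination at the pyranone 4-position. It may also fail to open the hindered, C3-branched pyranone before the diketone is cleaved by retro-Claisen reaction.
Fallback (sets out from 1, returns at 14): ring A is made first on the unbranched pyranone, for which the recyclization is directly known, and the stereocentre is set afterwards. Triacetic acid lactone 1 would be benzylated under Mitsunobu conditions (BnOH, PPh3, DIAD) to 4-(benzyloxy)-6-methyl-2H-pyran-2-one F1. F1 would be metalated with LiN(SiMe3)2 at −78 °C and added to aldehyde 8 to give 4-(benzyloxy)-6-[2-hydroxy-4-(4-methoxyphenyl)butyl]-2H-pyran-2-one F2. Dess–Martin oxidation would give 4-(benzyloxy)-6-[4-(4-methoxyphenyl)-2-oxobutyl]-2H-pyran-2-one F3, and Mg(OMe)2 in refluxing MeOH should fold it to 1-[4-(benzyloxy)-2,6-dihydroxyphenyl]-3-(4-methoxyphenyl)propan-1-one F4. F4 has two equivalent ring CH positions, each flanked by one free hydroxyl and the benzyl ether. Iminium-catalysed Friedel–Crafts-type conjugate addition of this phenol to cinnamaldehyde 2 with the same (S)-catalyst, followed by hemiacetal closure onto the only neighbouring free hydroxyl, should give 1-[(4S)-5-(benzyloxy)-2,7-dihydroxy-4-phenyl-3,4-dihydro-2H-chromen-8-yl]-3-(4-methoxyphenyl)propan-1-one F5. Oxidation of the lactol carbon with pyridinium chlorochromate (C5H5NH[CrO3Cl]) in CH2Cl2 then returns to 14.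

2. Step 5. Proton transfer may win over C–C bond formation: the dienolate can enolise the aliphatic aldehyde, or equilibrate to the ester enolate and start intermolecular Claisen condensation. The aldolate may also revert by retro-aldol reaction on warming.
Fallback (sets out from 7, returns at 11): the chain is introduced at the ketone oxidation level by acylation, which replaces steps 5 and 6. N-methoxy-N-methyl-3-(4-methoxyphenyl)propanamide F6 would be prepared from commercial methyl 3-(4-methoxyphenyl)propanoate with MeNHOMe·HCl and i-PrMgCl in THF. The dienolate of 7 (LiN(SiMe3)2, 1.05 equiv, THF, −78 °C) would be acylated with F6. The chelated tetrahedral adduct holds until aqueous quench, so no second equivalent of base is consumed and no enolisable aldehyde is present; work-up gives 11 directly.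

3. Step 4. Alkylation may go to the lactone carbonyl oxygen and give the isomeric 2-benzyloxy-4-pyranone, helped by the crowding of the 4-olate next to the branched C3 substituent.
Fallback (sets out from 6, returns at 7): Mitsunobu etherification with benzyl alcohol, PPh3 and DIAD in THF. Here the pyranone acts as the acid component toward an alkoxyphosphonium ion under neutral conditions, a mode known to deliver 4-alkoxy-2-pyranones; no new compound is made.

**Further compounds**
F1 | step 7 | 4-(benzyloxy)-6-methyl-2H-pyran-2-one | CC1=CC(OCc2ccccc2)=CC(=O)O1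
F2 | step 7 | 4-(benzyloxy)-6-[2-hydroxy-4-(4-methoxyphenyl)butyl]-2H-pyran-2-one | COc1ccc(CCC(O)CC2=CC(OCc3ccccc3)=CC(=O)O2)cc1
F3 | step 7 | 4-(benzyloxy)-6-[4-(4-methoxyphenyl)-2-oxobutyl]-2H-pyran-2-one | COc1ccc(CCC(=O)CC2=CC(OCc3ccccc3)=CC(=O)O2)cc1
F4 | step 7 | 1-[4-(benzyloxy)-2,6-dihydroxyphenyl]-3-(4-methoxyphenyl)propan-1-one | COc1ccc(CCC(=O)c2c(O)cc(OCc3ccccc3)cc2O)cc1
F5 | step 7 | 1-[(4S)-5-(benzyloxy)-2,7-dihydroxy-4-phenyl-3,4-dihydro-2H-chromen-8-yl]-3-(4-methoxyphenyl)propan-1-one | COc1ccc(CCC(=O)c2c(O)cc(OCc3ccccc3)c3c2OC(O)C[C@H]3c2ccccc2)cc1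
F6 | step 5 | N-methoxy-N-methyl-3-(4-methoxyphenyl)propanamide | CON(C)C(=O)CCc1ccc(OC)cc1
F0 | step 4 | none | none
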